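Ring A is cut at C10–C11 and C1–C14. Its C14(OAc)–C13(=O)–C12=C11(CH3) unit is a latent 1,4-dipole (C14 donor, C11 acceptor), the E-C1=C10 alkene is its Markovnikov-matched partner, and the C2 oxygen lies 1,3 to C11. The precursor is therefore a 2-acetoxy-3-methylcyclobutanone whose 3-alkoxy donor is the C2–O of an (S)-allylic alcohol. A Lewis acid opens the four-membered ring. Oxocarbenium–alkene closure and enolate capture then form both bonds and set C1, C10 and C14 in one operation. β-Elimination of the temporary C11–O bridge unveils the enone and C2–OH. Ring B and the butenolide are closed last by a Nozaki–Hiyama–Kishi reaction and an oxidative lactonisation.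

Key step: step 9

Remark on numbering (briarane skeleton, used throughout):
- C1 is the quaternary ring-fusion carbon (bears C15H3) and C10 the ring-fusion CH.
- C2 is CH–O-isobutyryl, C3/C4 are CH2CH2, and C9 is CH2.
- C5(=C6) bears C16H3 and C7 is the lactone CH–O.
- C8=C17 is the butenolide alkene (C17 bears C18H3) and C19 the lactone C=O.
- C11(=C12) bears C20H3, C13 is the ketone and C14 is CH–OAc.
- Ring A is C1, C10–C14. Ring B is the ten-membered ring C1–C10. Ring C is the butenolide.

Assumption: cyclobutanone 17 is carried on as the diastereomer mixture at C11 and C14, because both centres are erased when the ring opens.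

Step 1
Reactants: 1 nerol
Product: 2 neryl tert-butyldimethylsilyl ether
Conditions: TBSCl, imidazole, CH2Cl2, rt
Reagents that add atoms: tert-butyldimethylsilyl chloride (TBSCl), CC(C)(C)[Si](C)(C)Cl
Why: Silyl ether protection of the primary allylic alcohol (later O-7) leaves untouched the Z-alkene of nerol, which becomes C5=C6.

Step 2
Reactants: 2 neryl tert-butyldimethylsilyl ether
Product: 3 (Z)-6-(tert-butyldimethylsilyloxy)-4-methylhex-4-enal
Conditions: O3 (1.0 equiv, titrated solution), CH2Cl2, −78 °C; then Me2S, −78 °C → rt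
Reagents that add atoms: ozone, [O-][O+]=O
Why: Chemoselective ozonolysis should cleave the remote isopropylidene alkene first and give the C2 aldehyde, because that alkene is more electron-rich than the one carrying the inductively withdrawing allylic silyloxy group.

Step 3
Reactants: 4 propargyl alcohol; 5 1-bromobut-2-yne
Product: 6 hepta-2,5-diyn-1-ol
Conditions: CuI, NaI, K2CO3, DMF, rt
Reagents that add atoms: none
Why: Copper-mediated SN2 coupling of a terminal alkyne with a propargylic bromide (skipped-diyne synthesis) joins C8 to C9 under conditions too weakly basic for alkyne–allene isomerisation.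

Step 4
Reactants: 6 hepta-2,5-diyn-1-ol
Product: 8 (Z)-3-iodo-2-methylhept-2-en-5-yn-1-ol, via oxamagnesacyclopentene 7 (not isolated)
Conditions: MeMgBr (3 equiv), CuI (10 mol %), THF, 0 °C → rt; then I2, −78 → 0 °C
Reagents that add atoms: methylmagnesium bromide, C[Mg]Br; iodine, II
Why: Alkoxide-directed, copper-catalysed anti-carbomagnesiation of a 2-alkyn-1-ol puts CH3 on C17 and Mg on C8 inside a five-membered chelate, iodinolysis with retention fixes the tetrasubstituted Z-alkenyl iodide (I cis to CH2OH), and the undirected C1≡C10 alkyne should not react.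

Step 5
Reactants: 8 (Z)-3-iodo-2-methylhept-2-en-5-yn-1-ol
Product: 9 (Z)-tert-butyl[(3-iodo-2-methylhept-2-en-5-yn-1-yl)oxy]diphenylsilane
Conditions: TBDPSCl, imidazole, CH2Cl2, rt
Reagents that add atoms: tert-butyldiphenylsilyl chloride (TBDPSCl), CC(C)(C)[Si](Cl)(c1ccccc1)c1ccccc1
Why: Silyl ether protection with a group that outlasts the TBS ether allows O-7 and O-19 to be released at different times.

Step 6
Reactants: 9 TBDPS-protected iodo enyne; 3 (Z)-6-(tert-butyldimethylsilyloxy)-4-methylhex-4-enal
Product: 13 (2Z,5E,7S,10Z)-12-(tert-butyldimethylsilyloxy)-1-(tert-butyldiphenylsilyloxy)-3-iodo-2,6,10-trimethyldodeca-2,5,10-trien-7-yl acetate, via alkenylzirconocene chloride 10 (not isolated), via alkenyl(methyl)zinc 11 (not isolated), via methylzinc alkoxide 12 (not isolated)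
Conditions: Cp2Zr(H)Cl (slight excess), CH2Cl2, rt; Me2Zn, toluene, −65 °C; (+)-MIB [(2R)-3-exo-morpholinoisoborneol, 10 mol %], 3, −30 → 0 °C; then Ac2O, DMAP (cat.), rt
Reagents that add atoms: acetic anhydride, CC(=O)OC(C)=O
Why: Hydrozirconation (syn, Zr at the less hindered methyl-bearing alkyne carbon C1), Zr-to-Zn transmetalation and amino-alcohol-catalysed asymmetric alkenylzinc addition form C1–C2 with the E-alkene, (+)-MIB directing the alkenyl group to the Re face of 3 to give the (2S)-alkoxide, which acetic anhydride traps.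

Step 7
Reactants: 13 (7S)-allylic acetate
Product: 14 (S)-allylic isopropenyl ether (prop-1-en-2-yl ether on O-2)
Conditions: Cp2Ti(μ-Cl)(μ-CH2)AlMe2 (1.1 equiv), pyridine (cat.), toluene–THF, −40 → 0 °C; filtration through basic alumina
Reagents that add atoms: Tebbe reagent Cp2Ti(μ-Cl)(μ-CH2)AlMe2, C[Al-]1(C)C[Ti](C2C=CC=C2)(C2C=CC=C2)[Cl+]1
Why: Tebbe methylenation of the only carbonyl group in the molecule turns the acetate into the isopropenyl ether (C11, C12 and C20) far below the temperature of a Claisen rearrangement.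

Step 8
Reactants: 14 (S)-allylic isopropenyl ether; 15 acetoxyacetyl chloride
Product: 17 2-acetoxy-3-methylcyclobutanone bearing O-2 as the 3-alkoxy group (diastereomer mixture at C11 and C14), via acetoxyketene 16 (not isolated)
Conditions: 15 (slow addition), iPr2NEt, CH2Cl2, 0 °C → rt
Reagents that add atoms: none
Why: In this ketene–enol ether (2+2) cycloaddition the nucleophilic CH2 (C12) bonds to the ketene carbonyl carbon (C13) and the oxygen-bearing carbon (C11) bonds to C14, which gives the 3-alkoxycyclobutanone regiochemistry, the electron-rich enol ether outruns all other alkenes, and the new centres C11 and C14 form as a mixture that step 9 makes irrelevant.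

Step 9
Reactants: 17 2-acetoxy-3-alkoxy-3-methylcyclobutanone
Product: 20 (1R,2S,10S,11S,14S)-6-oxabicyclo[3.2.1]octan-3-one (ring A bridged by C2–O–C11), via tin enolate oxocarbenium zwitterion 18 (not isolated), via C1 oxolanyl cation 19 (not isolated)
Conditions: SnCl4 (30 mol %), 2,6-di-tert-butyl-4-methylpyridine (40 mol %), CH2Cl2 (0.01 M), −78 → −40 °C
Reagents that add atoms: none
Why: Proposed new method: SnCl4 binds the C13 ketone (and the acetate carbonyl) of 17 and heterolyses the donor–acceptor C11–C14 bond, which erases both cyclobutane stereocentres and gives the C14 tin enolate/C11 oxocarbenium zwitterion 18, C10 of the tethered E-alkene then attacks C11 (bond C10–C11) to give the tertiary C1 cation 19, and the enolate carbon C14 captures it (bond C1–C14). The closest known reaction types are the Lewis-acid formal (4+2) cycloaddition of 3-alkoxycyclobutanones with allylsilanes, silyl enol ethers and carbon-tethered alkenes, and the 5-endo Prins closure of oxocarbenium ions made from allylic alcohols that opens Prins–pinacol cascades; new here is that the donor oxygen itself is the tether. The oxolane closes 5-endo-trig with respect to both π bonds and ring A closes as a 6-(enolendo) attack on the cation, so that a 6-oxabicyclo[3.2.1]octan-3-one results. For C10 and C1, the C2 stereocentre selects the alkene face because only one transition state keeps the C3 chain exo (turned away from the forming ring A, with H-2 next to the C1 methyl), and the enolate, held over C1 by charge attraction and a three-atom link, adds on the face that C11 has taken, so the E geometry is translated into the trans C2/C9 relationship, while C11 follows from the tether and is erased in step 10. For C14, the acetate takes the equatorial site of the chair (an axial one would clash 1,3-diaxially with C9), and since H-14 is enolisable the rigid bicycle should also funnel any epimer to this configuration. The step needs cleavage of C11–C14 rather than C11–C12 (secured by chelation, by the more substituted bond and because the other cleavage would place the cation next to C–OAc) and attack by C1=C10 rather than C5=C6 or C8=C17 (secured by five-membered versus seven-membered closure and by the deactivating iodine).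

Step 10
Reactants: 20 6-oxabicyclo[3.2.1]octan-3-one
Product: 22 (1R,2S,10R,14S) ring-A enone 2-isobutyrate 14-acetate carrying both side chains, via hydroxy enone 21 (not isolated)
Conditions: CSA (10 mol %), CH2Cl2, 0 °C → rt; then pyridine, DMAP (cat.), (iPrCO)2O, rt
Reagents that add atoms: isobutyric anhydride, CC(C)C(=O)OC(=O)C(C)C
Why: Acid-catalysed β-elimination (retro-oxa-Michael) of the tertiary C11–O bond, antiperiplanar to axial H-12, releases the bridge and gives the conjugated enone and the C2 alcohol, DMAP-catalysed acylation esterifies that alcohol at once, and the base-free opening avoids an alkoxide that could take the acetyl group from O-14.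

Step 11
Reactants: 22 ring-A enone 2-isobutyrate
Product: 23 C7 allylic alcohol (TBDPS ether on O-19 retained)
Conditions: PPTS (cat.), MeOH, rt
Reagents that add atoms: none
Why: Acid-catalysed methanolysis cleaves the primary TBS ether far faster than the TBDPS ether (orthogonal silyl deprotection), and esters, enone and alkenyl iodide are inert.

Step 12
Reactants: 23 C7 allylic alcohol
Product: 24 (Z)-enal (C7 aldehyde)
Conditions: MnO2 (activated), CH2Cl2, rt
Reagents that add atoms: none
Why: MnO2 oxidation of an allylic alcohol is neutral and should give the enal without Z-to-E isomerisation, as in the oxidation of nerol to neral.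

Step 13
Reactants: 24 (Z)-enal
Product: 26 (7R)-macrocyclic bis-allylic alcohol (ring B closed), via alkenylchromium dichloride 25 (not isolated)
Conditions: CrCl2 (10 equiv), NiCl2 (cat.), DMSO–THF, rt, slow addition to a final 1 mM
Reagents that add atoms: none
Why: In the Nozaki–Hiyama–Kishi reaction, nickel-catalysed formation of the alkenylchromium reagent with retention of geometry and its chemoselective 1,2-addition to the aldehyde (ketone, enone and esters untouched) close ring B at C7–C8 under high dilution, the gauche C2 and C9 arms on ring A bring the ends together, and attack on the outer face of the s-trans enal should give the (7R)-alcohol.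

Step 14
Reactants: 26 (7R)-macrocyclic alcohol
Product: 27 (Z)-2-ene-1,4-diol (free O-7 and O-19)
Conditions: HF·pyridine, pyridine, THF, 0 °C → rt
Reagents that add atoms: none
Why: Buffered fluoride desilylation removes the TBDPS group without ionising the bis-allylic C7 alcohol or cleaving the esters.

Step 15
Reactants: 27 (Z)-2-ene-1,4-diol
Product: 30 target CNP0325467.3, via hydroxy enal 28 (not isolated), via lactol 29 (not isolated)
Conditions: TEMPO (20 mol %), PhI(OAc)2 (2.5 equiv), CH2Cl2, rt
Reagents that add atoms: none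
Why: In this TEMPO/PhI(OAc)2 oxidative lactonisation of a Z-2-ene-1,4-diol the oxoammonium salt oxidises the primary allylic alcohol selectively, the aldehyde closes to the lactol on the cis C7–OH, and a second oxidation gives the butenolide (ring C) without touching the C7 stereocentre.

Compound list
1 | nerol, (Z)-3,7-dimethylocta-2,6-dien-1-ol | CC(C)=CCC/C(C)=C\CO | starting material
2 | neryl tert-butyldimethylsilyl ether | CC(C)=CCC/C(C)=C\CO[Si](C)(C)C(C)(C)C | intermediate
3 | (Z)-6-(tert-butyldimethylsilyloxy)-4-methylhex-4-enal (C2–C7, C16) | O=CCC/C(C)=C\CO[Si](C)(C)C(C)(C)C | intermediate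
4 | propargyl alcohol | C#CCO | starting material
5 | 1-bromobut-2-yne | CC#CCBr | starting material
6 | hepta-2,5-diyn-1-ol | CC#CCC#CCO | intermediate
7 | oxamagnesacyclopentene chelate (Mg on C8, CH3 on C17), not isolated | CC#CCC1=C(C)CO[Mg]1 | intermediate
8 | (Z)-3-iodo-2-methylhept-2-en-5-yn-1-ol | CC#CC/C(I)=C(\C)CO | intermediate
9 | TBDPS ether of 8 | CC#CC/C(I)=C(\C)CO[Si](c1ccccc1)(c1ccccc1)C(C)(C)C | intermediate
10 | (E)-alkenylzirconocene chloride (Zr on C1), not isolated | Cl[Zr](C1C=CC=C1)(C1C=CC=C1)/C(C)=C/C/C(I)=C(\C)CO[Si](c1ccccc1)(c1ccccc1)C(C)(C)C | intermediate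
11 | (E)-alkenyl(methyl)zinc, not isolated | C[Zn]/C(C)=C/C/C(I)=C(\C)CO[Si](c1ccccc1)(c1ccccc1)C(C)(C)C | intermediate
12 | (2S)-methylzinc alkoxide, not isolated | CC(C)(C)[Si](C)(C)OC/C=C(/C)CC[C@H](O[Zn]C)/C(C)=C/C/C(I)=C(\C)CO[Si](c1ccccc1)(c1ccccc1)C(C)(C)C | intermediate
13 | (2Z,5E,7S,10Z)-12-(TBSO)-1-(TBDPSO)-3-iodo-2,6,10-trimethyldodeca-2,5,10-trien-7-yl acetate | CC(C)(C)[Si](C)(C)OC/C=C(/C)CC[C@H](OC(C)=O)/C(C)=C/C/C(I)=C(\C)CO[Si](c1ccccc1)(c1ccccc1)C(C)(C)C | intermediate
14 | isopropenyl ether of the (2S)-allylic alcohol | CC(C)(C)[Si](C)(C)OC/C=C(/C)CC[C@H](OC(C)=C)/C(C)=C/C/C(I)=C(\C)CO[Si](c1ccccc1)(c1ccccc1)C(C)(C)C | intermediate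
15 | acetoxyacetyl chloride | CC(=O)OCC(=O)Cl | starting material
16 | acetoxyketene, not isolated | CC(=O)OC=C=O | intermediate
17 | 2-acetoxy-3-methyl-3-[(2S)-alkoxy]cyclobutanone, mixture at C11 and C14 | CC(C)(C)[Si](C)(C)OC/C=C(/C)CC[C@H](OC1(C)CC(=O)C1OC(C)=O)/C(C)=C/C/C(I)=C(\C)CO[Si](c1ccccc1)(c1ccccc1)C(C)(C)C | intermediate
18 | ring-opened zwitterion: C11 oxocarbenium on O-2, C13/C14 tin enolate, not isolated | CC(C)(C)[Si](C)(C)OC/C=C(/C)CC[C@H]([O+]=C(C)CC(O[Sn-](Cl)(Cl)(Cl)Cl)=COC(C)=O)/C(C)=C/C/C(I)=C(\C)CO[Si](c1ccccc1)(c1ccccc1)C(C)(C)C | intermediate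
19 | oxolane with tertiary cation at C1 (C10–C11 formed), not isolated | CC(C)(C)[Si](C)(C)OC/C=C(/C)CC[C@@H]1O[C@@](C)(CC(O[Sn-](Cl)(Cl)(Cl)Cl)=COC(C)=O)[C@@H](C/C(I)=C(\C)CO[Si](c2ccccc2)(c2ccccc2)C(C)(C)C)[C+]1C | intermediate
20 | (1R,2S,10S,11S,14S)-6-oxabicyclo[3.2.1]octan-3-one: chair ring A bridged by C2–O–C11, equatorial 14-OAc, C3 chain exo on C2, C9 chain on C10 anti to the oxygen bridge | CC(C)(C)[Si](C)(C)OC/C=C(/C)CC[C@@H]1O[C@@]2(C)CC(=O)[C@@H](OC(C)=O)[C@]1(C)[C@@H]2C/C(I)=C(\C)CO[Si](c1ccccc1)(c1ccccc1)C(C)(C)C | intermediate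
21 | (1R,2S,10R,14S)-hydroxy enone (free C2–OH), not isolated | CC(C)(C)[Si](C)(C)OC/C=C(/C)CC[C@H](O)[C@@]1(C)[C@H](C/C(I)=C(\C)CO[Si](c2ccccc2)(c2ccccc2)C(C)(C)C)C(C)=CC(=O)[C@H]1OC(C)=O | intermediate
22 | (1R,2S,10R,14S)-enone, 2-isobutyrate, 14-acetate | CC(C)(C)[Si](C)(C)OC/C=C(/C)CC[C@H](OC(=O)C(C)C)[C@@]1(C)[C@H](C/C(I)=C(\C)CO[Si](c2ccccc2)(c2ccccc2)C(C)(C)C)C(C)=CC(=O)[C@H]1OC(C)=O | intermediate
23 | C7 primary allylic alcohol | OC/C=C(/C)CC[C@H](OC(=O)C(C)C)[C@@]1(C)[C@H](C/C(I)=C(\C)CO[Si](c2ccccc2)(c2ccccc2)C(C)(C)C)C(C)=CC(=O)[C@H]1OC(C)=O | intermediate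
24 | (Z)-enal (C7 aldehyde) with (Z)-alkenyl iodide at C8 | O=C/C=C(/C)CC[C@H](OC(=O)C(C)C)[C@@]1(C)[C@H](C/C(I)=C(\C)CO[Si](c2ccccc2)(c2ccccc2)C(C)(C)C)C(C)=CC(=O)[C@H]1OC(C)=O | intermediate
25 | alkenylchromium dichloride (Cr on C8), not isolated | O=C/C=C(/C)CC[C@H](OC(=O)C(C)C)[C@@]1(C)[C@H](C/C([Cr](Cl)Cl)=C(\C)CO[Si](c2ccccc2)(c2ccccc2)C(C)(C)C)C(C)=CC(=O)[C@H]1OC(C)=O | intermediate
26 | (1R,2S,7R,10R,14S)-macrocyclic alcohol, rings A and B closed, O-19 TBDPS ether | CC(=O)O[C@@H]1C(=O)C=C(C)[C@H]2C/C(=C(\C)CO[Si](c3ccccc3)(c3ccccc3)C(C)(C)C)[C@H](O)/C=C(/C)CC[C@H](OC(=O)C(C)C)[C@@]21C | intermediate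
27 | (7R)-(Z)-2-ene-1,4-diol | CC(=O)O[C@@H]1C(=O)C=C(C)[C@H]2C/C(=C(\C)CO)[C@H](O)/C=C(/C)CC[C@H](OC(=O)C(C)C)[C@@]21C | intermediate
28 | (7R)-hydroxy enal (C19 aldehyde), not isolated | CC(=O)O[C@@H]1C(=O)C=C(C)[C@H]2C/C(=C(\C)C=O)[C@H](O)/C=C(/C)CC[C@H](OC(=O)C(C)C)[C@@]21C | intermediate
29 | lactol (C19 hemiacetal, either anomer), not isolated | CC(=O)O[C@@H]1C(=O)C=C(C)[C@H]2CC3=C(C)C(O)O[C@@H]3/C=C(/C)CC[C@H](OC(=O)C(C)C)[C@@]21C | intermediate
30 | CNP0325467.3, (1R,2S,5Z,7R,10R,14S) | CC(=O)O[C@@H]1C(=O)C=C(C)[C@H]2CC3=C(C)C(=O)O[C@@H]3/C=C(/C)CC[C@H](OC(=O)C(C)C)[C@@]21C | target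

Total step count: 15.
Longest linear sequence: 13 steps (steps 3–15, from propargyl alcohol and 1-bromobut-2-yne). The nerol branch (steps 1–2) joins at step 6.

Steps most likely to fail

Step 9 (labelled step).
- What may go wrong: proton loss or a 1,2-hydride shift (H-2 or H-10) at the C1 cation, ionisation of the allylic C2–O bond, or collapse of the zwitterion to the acyclic β-alkoxy enone, each before C14 reaches C1.
- Fallback (known chemistry, both ring-A bonds still made in one operation): a type 2 intramolecular Diels–Alder reaction with a temporary silicon tether. It sets out from 13.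
- K2CO3 in MeOH would give the (S)-allylic alcohol F1, and excess Me2SiCl2 with Et3N would give its chlorodimethylsilyl ether F2.
- Acylation of 2-methoxypropene with 15 (pyridine, CH2Cl2) would give (E)-1-acetoxy-4-methoxypent-3-en-2-one F3.
- The C14 enol of F3 would be silylated by F2 (Et3N, NaI, MeCN) to the tethered 2-silyloxy diene F4 (C13–O–SiMe2–O–C2).
- Heating (toluene, BHT, 180 °C, sealed tube) should give the bridged bicyclo[4.3.1] adduct F5. The four-atom tether enforces the C14–C1/C11–C10 regiochemistry and passes on the C2 configuration.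
- AcOH–THF–H2O would cleave the enol silane and the tether to the β-methoxy ketone F6. Catalytic CSA would expel methanol.
- The sequence comes back to the route at 21, which is acylated as in the second half of step 10.

Step 13.
- What may go wrong: poor facial selectivity at the C7 aldehyde, because only the conformation of the forming ten-membered ring controls it. Slow closure would in addition let intermolecular coupling compete.
- Fallback: C7 is corrected after ring closure by an invertive substitution instead of relying on macrocyclic control. It sets out from 24.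
- The ring closure would then deliver the (7S)-alcohol F7.
- A Mitsunobu reaction (ClCH2CO2H, PPh3, DIAD, toluene, 0 °C) should give the (7R)-chloroacetate F8 with inversion.
- Thiourea with NaHCO3 in EtOH removes the chloroacetyl group in the presence of acetate and isobutyrate. The sequence comes back at 26.

Step 6.
- What may go wrong: erosion of enantioselectivity through uncatalysed background addition of the hindered trisubstituted alkenylzinc reagent, and incomplete regiocontrol in the hydrozirconation.
- Fallback: C2 is set by reagent-controlled ketone reduction instead of asymmetric C–C bond formation. It sets out from 9 and 3.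
- Hydrozirconation, transmetalation with Me2Zn and addition without ligand would give the racemic allylic alcohol F9.
- Dess–Martin periodinane would give the E-configured α-methyl enone F10.
- Corey–Bakshi–Shibata reduction with the (R)-methyl oxazaborolidine and catecholborane (toluene, −78 °C; alkenyl as the large group) should give the (S)-allylic alcohol F1, the same compound as in the first fallback.
- Ac2O, pyridine and DMAP bring the sequence back at 13.

Further compounds
F1 | step 9 | (S)-allylic alcohol (free C2–OH) | CC(C)(C)[Si](C)(C)OC/C=C(/C)CC[C@H](O)/C(C)=C/C/C(I)=C(\C)CO[Si](c1ccccc1)(c1ccccc1)C(C)(C)C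
F2 | step 9 | chlorodimethylsilyl ether of F1 | CC(C)(C)[Si](C)(C)OC/C=C(/C)CC[C@H](O[Si](C)(C)Cl)/C(C)=C/C/C(I)=C(\C)CO[Si](c1ccccc1)(c1ccccc1)C(C)(C)C
F3 | step 9 | (E)-1-acetoxy-4-methoxypent-3-en-2-one | CO/C(C)=C/C(=O)COC(C)=O
F4 | step 9 | silicon-tethered 1-acetoxy-2-silyloxy-4-methoxy diene | CC(C)(C)[Si](C)(C)OC/C=C(/C)CC[C@H](O[Si](C)(C)OC(=COC(C)=O)/C=C(/OC)C)/C(C)=C/C/C(I)=C(\C)CO[Si](c1ccccc1)(c1ccccc1)C(C)(C)C
F5 | step 9 | bridged bicyclo[4.3.1] Diels–Alder adduct (bridgehead enol silane, C11 undefined) | CC(C)(C)[Si](C)(C)OC/C=C(/C)CC[C@@H]1O[Si](C)(C)OC2=CC(C)(OC)[C@@H](C/C(I)=C(\C)CO[Si](c3ccccc3)(c3ccccc3)C(C)(C)C)[C@@]1(C)[C@@H]2OC(C)=O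
F6 | step 9 | β-methoxy ketone with free C2–OH (C11 undefined) | CC(C)(C)[Si](C)(C)OC/C=C(/C)CC[C@H](O)[C@@]1(C)[C@H](C/C(I)=C(\C)CO[Si](c2ccccc2)(c2ccccc2)C(C)(C)C)C(C)(OC)CC(=O)[C@H]1OC(C)=O
F7 | step 13 | (7S)-macrocyclic alcohol (7-epimer of 26) | CC(=O)O[C@@H]1C(=O)C=C(C)[C@H]2C/C(=C(\C)CO[Si](c3ccccc3)(c3ccccc3)C(C)(C)C)[C@@H](O)/C=C(/C)CC[C@H](OC(=O)C(C)C)[C@@]21C
F8 | step 13 | (7R)-chloroacetate | CC(=O)O[C@@H]1C(=O)C=C(C)[C@H]2C/C(=C(\C)CO[Si](c3ccccc3)(c3ccccc3)C(C)(C)C)[C@H](OC(=O)CCl)/C=C(/C)CC[C@H](OC(=O)C(C)C)[C@@]21C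
F9 | step 6 | racemic allylic alcohol | CC(C)(C)[Si](C)(C)OC/C=C(/C)CCC(O)/C(C)=C/C/C(I)=C(\C)CO[Si](c1ccccc1)(c1ccccc1)C(C)(C)C
F10 | step 6 | (E)-α-methyl enone (C2 ketone) | CC(C)(C)[Si](C)(C)OC/C=C(/C)CCC(=O)/C(C)=C/C/C(I)=C(\C)CO[Si](c1ccccc1)(c1ccccc1)C(C)(C)C
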